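**Plan**
- Retrosynthesis removes the C6=C7 unsaturation, then the C11 and C14 quinone oxygens and the 12-O-acetyl group, then cuts the lactone O–C20 bond (back to a C19 carboxamide and a C20 methyl), and last the C13–isopropyl bond.
- Forward: rings A, B and C come intact from podocarpic acid 1; propan-2-ol 2 supplies the isopropyl group at C13, C19 becomes the primary amide, and the bridged lactone (the only ring made) closes by radical functionalisation of C20–H. Ring C is then raised to the 12-acetoxy-11,14-quinone and C6=C7 is introduced last.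
- Enabling feature (abietane numbering: ring A = C1–C5, C10; ring B = C5–C10; ring C = C8, C9, C11–C14): C19 on C4 and C20 on C10 are 1,3-diaxial on the β-face of ring A and are joined through oxygen in the target. Podocarpic acid already has C4, C5, C10 and the C12 oxygen, with C20 as a methyl group.
- Stereochemistry: C4, C5 and C10 are taken unchanged from the chiral pool; no other permanent stereocentre exists, and the transient C7 bromide is destroyed on elimination.

Key step: step 4

Remark: the configuration in the target SMILES at C4, C5 and C10 is that of natural (+)-podocarpic acid (C19 β on C4, 5α-H, C20 β on C10), so no centre is inverted; all abietane names below imply this configuration.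

Step 1
Reactants: 1 podocarpic acid; 2 propan-2-ol
Product: 3 12-hydroxyabieta-8,11,13-trien-19-oic acid (13-isopropylpodocarpic acid)
Conditions: i-PrOH (5 equiv), BF3·OEt2 (3 equiv), ClCH2CH2Cl, 60 °C
Reagents that add atoms: none
Why: Friedel–Crafts alkylation of the phenol ring should go ortho to the hydroxyl at C13, because the para carbon C8 is substituted and the other ortho carbon C11 is shielded by the C1 methylene and the C20 methyl, while the hindered axial acid does not esterify.

Step 2
Reactants: 3 12-hydroxyabieta-8,11,13-trien-19-oic acid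
Product: 4 12-methoxyabieta-8,11,13-trien-19-oic acid
Conditions: Me2SO4 (1.2 equiv), NaOH (10% aq.), 0 °C → rt; then HCl to pH 2
Reagents that add atoms: dimethyl sulfate, COS(=O)(=O)OC
Why: Williamson O-methylation in aqueous alkali, where the phenoxide is far more nucleophilic than the hydrated, hindered axial carboxylate, so the acid should be recovered free on acidification.

Step 3
Reactants: 4 12-methoxyabieta-8,11,13-trien-19-oic acid
Product: 6 12-methoxyabieta-8,11,13-trien-19-amide, via acid chloride 5 (not isolated)
Conditions: (COCl)2, DMF (cat.), CH2Cl2, 0 °C → rt; evaporate; NH3 (0.5 M in 1,4-dioxane), THF, 0 °C → rt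
Reagents that add atoms: ammonia, N
Why: Activation of the hindered tertiary acid as its chloride (Vilsmeier-type chloroiminium catalysis) followed by acyl substitution with ammonia, a nucleophile small enough to reach the axial carbonyl.

Step 4
Reactants: 6 12-methoxyabieta-8,11,13-trien-19-amide
Product: 10 12-methoxyabieta-8,11,13-trien-19,20-olide, via N-iodoamide 7 (not isolated), via C20 iodide 8 (not isolated), via iminolactone 9 (not isolated)
Conditions: PhI(OAc)2 (2.5 equiv), I2 (1.2 equiv), ClCH2CH2Cl, visible light (tungsten lamp), 25–40 °C; then THF/H2O, 60 °C; Na2S2O3 wash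
Reagents that add atoms: water, O
Why: PhI(OAc)2 and I2 form acetyl hypoiodite, which N-iodinates the primary amide (7); visible light cleaves the N–I bond and the amidyl radical on the axial C19 carbonyl abstracts a hydrogen of the 1,3-diaxial C20 methyl through a seven-membered transition state (1,6-transfer), the C20 radical is iodinated (8), the neutral amide oxygen displaces the neopentyl iodide (helped by oxidation of the iodide to a trivalent-iodine leaving group by excess PhI(OAc)2) to give iminolactone 9, and water hydrolyses the C=N bond. The closest known reaction type is the N-iodoamide form of the Hofmann–Löffler–Freytag reaction, which turns carboxamides into lactones, and hydrogen abstraction from C20 by a nitrogen radical placed on C19 is known for this 1,3-diaxial pair in related diterpenoids. The one ring that closes is the six-membered lactone C19–O–C20–C10–C5–C4, by 6-exo-tet O-alkylation. No stereocentre is formed; C4, C5 and C10 are not touched. The step needs C20–H to win over the axial C2–H and C6–H (both open to 1,5-transfer) and over iodination of the anisole ring: the freely rotating methyl can offer a C–H bond collinear with nitrogen while the axial ring C–H bonds run parallel to the C4–C19 bond, and the only activated aryl position, C11, is shielded by C1 and C20. A neutral, non-nucleophilic medium suppresses Hofmann rearrangement of the N-iodoamide.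

Step 5
Reactants: 10 12-methoxyabieta-8,11,13-trien-19,20-olide
Product: 11 12-hydroxyabieta-8,11,13-trien-19,20-olide
Conditions: BBr3 (3 equiv), CH2Cl2, −78 → 0 °C; H2O
Reagents that add atoms: none
Why: Lewis-acid cleavage of the aryl methyl ether (BBr3 demethylation) by bromide attack on the O-methyl group, while the lactone should survive because its alkyl carbon C20 is neopentyl and its carbonyl sits on the quaternary C4.

Step 6
Reactants: 11 12-hydroxyabieta-8,11,13-trien-19,20-olide
Product: 13 11,12-dihydroxyabieta-8,11,13-trien-19,20-olide, via ortho-quinone 12 (not isolated)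
Conditions: (PhSeO)2O (1 equiv), THF, 50 °C; then Na2S2O4 (aq.), rt, N2
Reagents that add atoms: benzeneseleninic anhydride, O=[Se](c1ccccc1)O[Se](=O)c1ccccc1
Why: ortho-Oxygenation of a para-blocked phenol by benzeneseleninic anhydride ([2,3]-sigmatropic shift of the aryl seleninate) delivers oxygen to C11, the only free ortho carbon, and immediate dithionite reduction keeps the ortho-quinone from tautomerising to the C7 quinone methide.

Step 7
Reactants: 13 11,12-dihydroxyabieta-8,11,13-trien-19,20-olide
Product: 14 12-acetoxy-11-hydroxyabieta-8,11,13-trien-19,20-olide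
Conditions: Ac2O (1.05 equiv), pyridine, CH2Cl2, 0 °C
Reagents that add atoms: acetic anhydride, CC(=O)OC(C)=O
Why: Kinetic O-acylation should take the less hindered O12 hydroxyl, since O11 is buried between C1, the C20 methylene and O12, and an acetyl group placed on O11 can move to O12 by acyl migration.

Step 8
Reactants: 14 12-acetoxy-11-hydroxyabieta-8,11,13-trien-19,20-olide
Product: 15 12-acetoxy-11,14-dioxoabieta-8,12-dien-19,20-olide
Conditions: (KSO3)2NO (2.5 equiv), KH2PO4 (aq.), acetone, rt
Reagents that add atoms: potassium nitrosodisulfonate, [K+].[K+].[O]N(S(=O)(=O)[O-])S(=O)(=O)[O-]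
Why: Teuber oxidation, in which the nitroxyl radical removes the 11-OH hydrogen and a second equivalent couples at the free para carbon C14, so that loss of imidodisulfonate gives the 11,14-para-quinone with the 12-acetate in place.

Step 9
Reactants: 15 12-acetoxy-11,14-dioxoabieta-8,12-dien-19,20-olide
Product: 17 12-acetoxy-11,14-dioxoabieta-6,8,12-trien-19,20-olide (target), via 7α-bromide 16 (not isolated)
Conditions: NBS (1.1 equiv), AIBN (cat.), PhCF3, 80 °C; then 2,4,6-collidine, 80 °C
Reagents that add atoms: none
Why: Wohl–Ziegler bromination at C7, the only secondary position allylic to the quinone C8=C9 bond (the isopropyl methine lies in the ring plane between O12 and the C14 carbonyl and is poorly aligned for abstraction), followed by anti elimination of the pseudo-axial 7α-bromide with the axial 6β-hydrogen under a hindered pyridine base, should give the conjugated C6=C7 bond and remove the transient C7 centre.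

**Compound list**
1 | podocarpic acid | C[C@]12CCC[C@](C)(C(=O)O)[C@@H]1CCc1ccc(O)cc12 | starting material
2 | propan-2-ol | CC(C)O | starting material
3 | 12-hydroxyabieta-8,11,13-trien-19-oic acid | C[C@]12CCC[C@](C)(C(=O)O)[C@@H]1CCc1cc(C(C)C)c(O)cc12 | intermediate
4 | 12-methoxyabieta-8,11,13-trien-19-oic acid | C[C@]12CCC[C@](C)(C(=O)O)[C@@H]1CCc1cc(C(C)C)c(OC)cc12 | intermediate
5 | 12-methoxyabieta-8,11,13-trien-19-oyl chloride (formed in situ) | C[C@]12CCC[C@](C)(C(Cl)=O)[C@@H]1CCc1cc(C(C)C)c(OC)cc12 | intermediate
6 | 12-methoxyabieta-8,11,13-trien-19-amide | C[C@]12CCC[C@](C)(C(N)=O)[C@@H]1CCc1cc(C(C)C)c(OC)cc12 | intermediate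
7 | N-iodo-12-methoxyabieta-8,11,13-trien-19-amide (formed in situ) | C[C@]12CCC[C@](C)(C(=O)NI)[C@@H]1CCc1cc(C(C)C)c(OC)cc12 | intermediate
8 | 20-iodo-12-methoxyabieta-8,11,13-trien-19-amide (formed in situ) | IC[C@]12CCC[C@](C)(C(N)=O)[C@@H]1CCc1cc(C(C)C)c(OC)cc12 | intermediate
9 | 19-imino-12-methoxy-19,20-epoxyabieta-8,11,13-triene (iminolactone, formed in situ) | N=C1OC[C@]23CCC[C@@]1(C)[C@@H]2CCc1cc(C(C)C)c(OC)cc13 | intermediate
10 | 12-methoxyabieta-8,11,13-trien-19,20-olide | O=C1OC[C@]23CCC[C@@]1(C)[C@@H]2CCc1cc(C(C)C)c(OC)cc13 | intermediate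
11 | 12-hydroxyabieta-8,11,13-trien-19,20-olide | O=C1OC[C@]23CCC[C@@]1(C)[C@@H]2CCc1cc(C(C)C)c(O)cc13 | intermediate
12 | 11,12-dioxoabieta-8,13-dien-19,20-olide (ortho-quinone, formed in situ) | O=C1OC[C@]23CCC[C@@]1(C)[C@@H]2CCC1=C3C(=O)C(=O)C(C(C)C)=C1 | intermediate
13 | 11,12-dihydroxyabieta-8,11,13-trien-19,20-olide | O=C1OC[C@]23CCC[C@@]1(C)[C@@H]2CCc1cc(C(C)C)c(O)c(O)c13 | intermediate
14 | 12-acetoxy-11-hydroxyabieta-8,11,13-trien-19,20-olide | O=C1OC[C@]23CCC[C@@]1(C)[C@@H]2CCc1cc(C(C)C)c(OC(C)=O)c(O)c13 | intermediate
15 | 12-acetoxy-11,14-dioxoabieta-8,12-dien-19,20-olide | O=C1OC[C@]23CCC[C@@]1(C)[C@@H]2CCC1=C3C(=O)C(OC(C)=O)=C(C(C)C)C1=O | intermediate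
16 | 12-acetoxy-7α-bromo-11,14-dioxoabieta-8,12-dien-19,20-olide (formed in situ) | O=C1OC[C@]23CCC[C@@]1(C)[C@@H]2C[C@@H](Br)C1=C3C(=O)C(OC(C)=O)=C(C(C)C)C1=O | intermediate
17 | 12-acetoxy-11,14-dioxoabieta-6,8,12-trien-19,20-olide | CC(=O)OC1=C(C(C)C)C(=O)C2=C(C1=O)[C@]13CCC[C@](C)(C(=O)OC1)[C@@H]3C=C2 | target

Total step count: 9. Longest linear sequence: 9 steps (1 → 17).

**Steps most likely to fail**

Step 4. The amidyl radical may take hydrogen from the axial C2–H or C6–H instead of C20–H, the N-iodoamide may rearrange to the isocyanate, or the neopentyl iodide may fail to close. The fallback sets out from acid 4 and replaces the radical chain by a nitrene insertion. The chloride 5 with NaN3 (acetone/H2O, 0 °C) would give 12-methoxyabieta-8,11,13-trien-19-oyl azide F1. Irradiation in cyclohexane (Pyrex-filtered mercury lamp) generates the acyl nitrene, which inserts into a C20–H bond to give the δ-lactam F2. N-Nitrosation (NaNO2, Ac2O/AcOH, 0 °C) would give the N-nitrosolactam F3, and warming in an inert solvent (N-nitrosoamide rearrangement with loss of N2) exchanges N for O at C20, returning to the route at lactone 10.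

Step 9. The quinone may trap radicals and stall the bromination chain, abstraction may occur at the isopropyl methine, or the activated 12-acetate may be lost during dehydrobromination. The fallback sets out from 15 and brominates at the aromatic oxidation level. Reductive acetylation (Zn, Ac2O, NaOAc) gives 11,12,14-triacetoxyabieta-8,11,13-trien-19,20-olide F4. Benzylic Wohl–Ziegler bromination (NBS, AIBN) gives the 7α-bromo triacetate F5, and DBU in toluene eliminates HBr to the 6,7-dehydro triacetate F6. K2CO3/MeOH under air removes the three acetates to the 11,12,14-triol F7, which autoxidises to the 6,7-dehydro hydroxyquinone F8. Ac2O/pyridine then acetylates the single hydroxyl, returning to the route at target 17.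

Step 7. Both hydroxyls may be acetylated, or the acetyl group may migrate between O12 and O11 before oxidation. The fallback sets out from catechol 13 and uses a group that cannot migrate. Mono-O-methylation (MeI, K2CO3, acetone; O12 is the established site in 11,12-dihydroxyabietatrienes) gives 11-hydroxy-12-methoxyabieta-8,11,13-trien-19,20-olide F9. Teuber oxidation with (KSO3)2NO gives the 12-methoxy-11,14-quinone F10, and hydrolysis of this vinylogous ester (dilute aq. NaOH, then acid) gives the 12-hydroxy-11,14-quinone F11. Its single hydroxyl is acetylated (Ac2O, pyridine), returning to the route at 15.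

**Further compounds**
F1 | step 4 | 12-methoxyabieta-8,11,13-trien-19-oyl azide | C[C@]12CCC[C@](C)(C(=O)N=[N+]=[N-])[C@@H]1CCc1cc(C(C)C)c(OC)cc12
F2 | step 4 | 12-methoxy-19-oxo-19,20-epiminoabieta-8,11,13-triene (δ-lactam) | O=C1NC[C@]23CCC[C@@]1(C)[C@@H]2CCc1cc(C(C)C)c(OC)cc13
F3 | step 4 | N-nitroso-12-methoxy-19-oxo-19,20-epiminoabieta-8,11,13-triene | O=C1N(N=O)C[C@]23CCC[C@@]1(C)[C@@H]2CCc1cc(C(C)C)c(OC)cc13
F4 | step 9 | 11,12,14-triacetoxyabieta-8,11,13-trien-19,20-olide | O=C1OC[C@]23CCC[C@@]1(C)[C@@H]2CCc1c(OC(C)=O)c(C(C)C)c(OC(C)=O)c(OC(C)=O)c13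
F5 | step 9 | 11,12,14-triacetoxy-7α-bromoabieta-8,11,13-trien-19,20-olide | O=C1OC[C@]23CCC[C@@]1(C)[C@@H]2C[C@@H](Br)c1c(OC(C)=O)c(C(C)C)c(OC(C)=O)c(OC(C)=O)c13
F6 | step 9 | 11,12,14-triacetoxyabieta-6,8,11,13-tetraen-19,20-olide | O=C1OC[C@]23CCC[C@@]1(C)[C@@H]2C=Cc1c(OC(C)=O)c(C(C)C)c(OC(C)=O)c(OC(C)=O)c13
F7 | step 9 | 11,12,14-trihydroxyabieta-6,8,11,13-tetraen-19,20-olide | O=C1OC[C@]23CCC[C@@]1(C)[C@@H]2C=Cc1c(O)c(C(C)C)c(O)c(O)c13
F8 | step 9 | 12-hydroxy-11,14-dioxoabieta-6,8,12-trien-19,20-olide | O=C1OC[C@]23CCC[C@@]1(C)[C@@H]2C=CC1=C3C(=O)C(O)=C(C(C)C)C1=O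
F9 | step 7 | 11-hydroxy-12-methoxyabieta-8,11,13-trien-19,20-olide | O=C1OC[C@]23CCC[C@@]1(C)[C@@H]2CCc1cc(C(C)C)c(OC)c(O)c13
F10 | step 7 | 12-methoxy-11,14-dioxoabieta-8,12-dien-19,20-olide | O=C1OC[C@]23CCC[C@@]1(C)[C@@H]2CCC1=C3C(=O)C(OC)=C(C(C)C)C1=O
F11 | step 7 | 12-hydroxy-11,14-dioxoabieta-8,12-dien-19,20-olide | O=C1OC[C@]23CCC[C@@]1(C)[C@@H]2CCC1=C3C(=O)C(O)=C(C(C)C)C1=O
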